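**Plan**
- Retrosynthesis: cut first the C5–CH2 bond of the bibenzyl (sp2–sp3 Suzuki–Miyaura; C5 carries a triflate as helper). Then cut together the C4–C4a and O1–C8a bonds of the pyran ring (aryne plus prenal; O1–C2 closes in the same cascade). Last, cut the prenyl–O7 bond and the C7–O bond (C–H borylation/oxidation).
- Forward: the benzene ring is bought as a mirror-symmetric 2-silyl-1,3-bis(triflate). Oxygen is put on the future C7 and prenylated, the pyran ring arises in step 3, and the 4-hydroxyphenethyl chain is joined last at C5.
- Enabling feature: C4a and C8a are adjacent carbons of the benzo ring, and C5, C7 and C8a are mutually meta. An aryne across C4a–C8a therefore comes from a symmetric precursor, and the O1–C2(CH3)2–C3=C4 unit is prenal with its oxygen transposed.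
- Helper: the C5 triflate is the second, equivalent leaving group of the precursor. It polarises the aryne so that the carbonyl oxygen goes to C8a and the carbonyl carbon to C4a, and it leaves in the final cross-coupling.
- Stereochemistry: the target has no stereocentre; the C3=C4 double bond is cis by ring constraint, so nothing has to be controlled.

Key step: step 3

Assumption: silyl bis(triflate) 1 is taken as a catalogue compound (it is sold as a two-fold aryne precursor).

**Step 1**
Reactants: 1 2-(trimethylsilyl)-1,3-phenylene bis(trifluoromethanesulfonate)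
Product: 3 5-hydroxy-2-(trimethylsilyl)-1,3-phenylene bis(trifluoromethanesulfonate), via aryl pinacol boronate 2 (not isolated)
Conditions: [Ir(OMe)(cod)]2 (1.5 mol%), dtbpy (3 mol%), B2pin2 (1.0 equiv), THF, 80 °C; concentrate; Oxone (KHSO5, 1.1 equiv), acetone/H2O, rt, 15 min
Reagents that add atoms: potassium peroxymonosulfate (active salt of Oxone), [K+].[O-]S(=O)(=O)OO, gives the phenol oxygen; bis(pinacolato)diboron, CC1(C)OB(OC1(C)C)B1OC(C)(C)C(C)(C)O1, gives the boryl group of intermediate 2 only
Why: Iridium-catalysed aromatic C–H borylation is sterically governed, so only C5–H, the one hydrogen of 1 without an ortho substituent, should react, and the boronate is then oxidised to the phenol in the same flask (one-pot C–H borylation/oxidation), conditions that silylaryl triflates should tolerate.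

**Step 2**
Reactants: 3 5-hydroxy-2-(trimethylsilyl)-1,3-phenylene bis(trifluoromethanesulfonate); 4 prenyl bromide (1-bromo-3-methylbut-2-ene)
Product: 5 5-[(3-methylbut-2-en-1-yl)oxy]-2-(trimethylsilyl)-1,3-phenylene bis(trifluoromethanesulfonate)
Conditions: K2CO3 (1.5 equiv), acetone, rt
Reagents that add atoms: none
Why: Williamson etherification: the acidic phenol (two meta triflates) is deprotonated by K2CO3 and the phenoxide displaces bromide at the primary allylic carbon by SN2, while carbonate without fluoride or crown ether should not attack silicon at room temperature.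

**Step 3**
Reactants: 5 5-[(3-methylbut-2-en-1-yl)oxy]-2-(trimethylsilyl)-1,3-phenylene bis(trifluoromethanesulfonate); 6 prenal (3-methylbut-2-enal)
Product: 10 2,2-dimethyl-7-[(3-methylbut-2-en-1-yl)oxy]-2H-chromen-5-yl trifluoromethanesulfonate, via 3-triflyloxy aryne 7 (not isolated), via benzoxete 8 (not isolated), via ortho-quinone methide 9 (not isolated)
Conditions: CsF (3 equiv), 6 (5 equiv), MeCN, rt, slow addition of 5
Reagents that add atoms: none
Why: Fluoride attacks silicon and the aryl anion expels one of the two equivalent triflates, so a single aryne 7 forms whichever triflate leaves. The carbonyl oxygen of prenal adds to the aryne carbon remote from the remaining triflate (the more linear, more electrophilic terminus; the developing aryl anion sits next to the inductively withdrawing OTf), and this anion closes on the oxocarbenium carbon, a stepwise polar [2+2] that makes the O1–C8a and C4–C4a bonds and the four-membered ring of 8. Strain drives 4π-electrocyclic opening of 8 to the Z ortho-quinone methide 9, and the pyran ring then closes by thermal disrotatory oxa-6π electrocyclisation (O1–C2 bond) with return of aromaticity. The closest known reaction type is the fluoride-triggered annulation of arynes from silylaryl triflates with α,β-unsaturated aldehydes to 2H-chromenes, combined with the regioselective chemistry of 3-triflyloxyarynes released from 2-silyl-1,3-bis(triflates). No stereocentre arises in 10 (the benzoxete carbon of 8 is racemic and becomes planar again) and the C3=C4 bond is cis by ring constraint. The step needs regioselectivity (oxygen at C8a, not C4a), which the C5 triflate secures against the weaker opposite bias of the C7 ether, and it needs ring closure to outrun loss of the second triflate or capture of 9 by another aryne, which the intramolecular closures, excess prenal and slow aryne release should secure.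

**Step 4**
Reactants: 10 2,2-dimethyl-7-[(3-methylbut-2-en-1-yl)oxy]-2H-chromen-5-yl trifluoromethanesulfonate; 11 4-acetoxystyrene (4-ethenylphenyl acetate)
Product: 14 4-{2-[2,2-dimethyl-7-[(3-methylbut-2-en-1-yl)oxy]-2H-chromen-5-yl]ethyl}phenol, via alkyl-9-BBN borane 12 (not isolated), via aryl acetate 13 (not isolated)
Conditions: 11 (1.6 equiv), 9-BBN-H (1.5 equiv), THF, 0 °C to rt; then 10, Pd(OAc)2 (5 mol%), SPhos (10 mol%), K3PO4 (3 M aq, 3 equiv), THF, 60 °C; then NaOH (2 M aq), MeOH, rt
Reagents that add atoms: 9-borabicyclo[3.3.1]nonane (9-BBN-H), B1C2CCCC1CCC2, gives the boron of intermediate 12 and only hydrogen to the product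
Why: 9-BBN adds anti-Markovnikov to the styrene without touching the aryl acetate, the B-alkyl Suzuki–Miyaura coupling (zerovalent palladium with SPhos inserts into the hindered, electron-rich C5–OTf bond and the phosphate-activated borane transmetalates) joins the sp3 carbon to C5 and removes the helper triflate, and hydroxide then saponifies the phenyl acetate without harm to the prenyl ether or the chromene.

**Compound list**
1 | 2-(trimethylsilyl)-1,3-phenylene bis(trifluoromethanesulfonate) | C[Si](C)(C)c1c(OS(=O)(=O)C(F)(F)F)cccc1OS(=O)(=O)C(F)(F)F | starting material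
2 | 5-(4,4,5,5-tetramethyl-1,3,2-dioxaborolan-2-yl)-2-(trimethylsilyl)-1,3-phenylene bis(trifluoromethanesulfonate) | C[Si](C)(C)c1c(OS(=O)(=O)C(F)(F)F)cc(cc1OS(=O)(=O)C(F)(F)F)B1OC(C)(C)C(C)(C)O1 | intermediate
3 | 5-hydroxy-2-(trimethylsilyl)-1,3-phenylene bis(trifluoromethanesulfonate) | C[Si](C)(C)c1c(OS(=O)(=O)C(F)(F)F)cc(O)cc1OS(=O)(=O)C(F)(F)F | intermediate
4 | prenyl bromide (1-bromo-3-methylbut-2-ene) | CC(C)=CCBr | starting material
5 | 5-[(3-methylbut-2-en-1-yl)oxy]-2-(trimethylsilyl)-1,3-phenylene bis(trifluoromethanesulfonate) | C[Si](C)(C)c1c(OS(=O)(=O)C(F)(F)F)cc(OCC=C(C)C)cc1OS(=O)(=O)C(F)(F)F | intermediate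
6 | prenal (3-methylbut-2-enal) | CC(C)=CC=O | starting material
7 | 5-[(3-methylbut-2-en-1-yl)oxy]-3-[(trifluoromethanesulfonyl)oxy]benzyne (1,2-didehydrobenzene) | CC(C)=CCOC1=CC#CC(OS(=O)(=O)C(F)(F)F)=C1 | intermediate
8 | 2-(2-methylprop-1-en-1-yl)-5-[(3-methylbut-2-en-1-yl)oxy]-2H-benzoxet-3-yl trifluoromethanesulfonate (racemic) | CC(C)=CC1Oc2cc(OCC=C(C)C)cc(OS(=O)(=O)C(F)(F)F)c21 | intermediate
9 | (6Z)-6-(3-methylbut-2-en-1-ylidene)-3-[(3-methylbut-2-en-1-yl)oxy]-5-[(trifluoromethanesulfonyl)oxy]cyclohexa-2,4-dien-1-one | CC(C)=C/C=C1\C(=O)C=C(OCC=C(C)C)C=C1OS(=O)(=O)C(F)(F)F | intermediate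
10 | 2,2-dimethyl-7-[(3-methylbut-2-en-1-yl)oxy]-2H-chromen-5-yl trifluoromethanesulfonate | CC(C)=CCOc1cc(OS(=O)(=O)C(F)(F)F)c2c(c1)OC(C)(C)C=C2 | intermediate
11 | 4-acetoxystyrene (4-ethenylphenyl acetate) | CC(=O)Oc1ccc(C=C)cc1 | starting material
12 | 4-[2-(9-borabicyclo[3.3.1]nonan-9-yl)ethyl]phenyl acetate | CC(=O)Oc1ccc(CCB2C3CCCC2CCC3)cc1 | intermediate
13 | 4-{2-[2,2-dimethyl-7-[(3-methylbut-2-en-1-yl)oxy]-2H-chromen-5-yl]ethyl}phenyl acetate | CC(=O)Oc1ccc(CCc2cc(OCC=C(C)C)cc3OC(C)(C)C=Cc23)cc1 | intermediate
14 | 4-{2-[2,2-dimethyl-7-[(3-methylbut-2-en-1-yl)oxy]-2H-chromen-5-yl]ethyl}phenol | CC(C)=CCOc1cc(CCc2ccc(O)cc2)c2c(c1)OC(C)(C)C=C2 | target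

**Step count**
Total steps: 4. Longest linear sequence: 4 steps (1 → 3 → 5 → 10 → 14).

**Steps most likely to fail**

1. Step 3. The aryl anion formed after oxygen attack may lose the neighbouring triflate (a second aryne) before it closes on carbon. The quinone methide may also be captured by another aryne before it electrocyclises, and prenal may self-condense under fluoride. The fallback sets out from 5 and 6 and returns at 10. Prenal 6 is condensed with N-tert-butylhydroxylamine (MgSO4, CH2Cl2) to (Z)-N-tert-butyl-C-(2-methylprop-1-en-1-yl)nitrone F1. The aryne from 5 (CsF, MeCN, rt) should be trapped by this nitrone in a concerted (3+2) cycloaddition, in which no free aryl anion and no quinone methide is present. With the same sense of addition (oxygen to the carbon remote from the triflate) this should give 2-tert-butyl-3-(2-methylprop-1-en-1-yl)-6-[(3-methylbut-2-en-1-yl)oxy]-2,3-dihydro-1,2-benzoxazol-4-yl trifluoromethanesulfonate F2. Zn in AcOH should cleave the N–O bond to 2-[1-(tert-butylamino)-3-methylbut-2-en-1-yl]-3-hydroxy-5-[(3-methylbut-2-en-1-yl)oxy]phenyl trifluoromethanesulfonate F3. Heating this Mannich-type base in toluene (110 °C) should expel tert-butylamine to give quinone methide 9 in the absence of any aryne, and 9 should close to 10.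

2. Step 4. Transmetalation of the sp3 borane at the hindered C5–palladium centre may be slow, so that β-hydride elimination or protodeboronation of the borane, hydrolysis of the triflate, or palladium-allyl ionisation of the prenyl ether take over. The fallback sets out from 10 and returns at 13, with the roles of the partners reversed. Compound 10 is vinylated with potassium vinyltrifluoroborate (PdCl2(dppf), Cs2CO3, THF/H2O, 70 °C; an sp2 partner without β-hydrogen) to 5-ethenyl-2,2-dimethyl-7-[(3-methylbut-2-en-1-yl)oxy]-2H-chromene F4. 9-BBN-H (1.0 equiv, THF, 0 °C) should add only to the terminal vinyl group, since the trisubstituted prenyl alkene and the cis-disubstituted chromene alkene next to a quaternary carbon react far more slowly. This should give 9-{2-[2,2-dimethyl-7-[(3-methylbut-2-en-1-yl)oxy]-2H-chromen-5-yl]ethyl}-9-borabicyclo[3.3.1]nonane F5. B-alkyl Suzuki–Miyaura coupling of this borane with 4-iodophenyl acetate (PdCl2(dppf), K3PO4, THF/DMF, rt to 40 °C; fast oxidative addition, unhindered aryl palladium) should give 13, which is saponified as in step 4.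

3. Step 2. Carbonate may attack silicon and release the aryne prematurely, or the C–Si bond para to the phenoxide may be cleaved. The fallback sets out from 3 and returns at 5. It is a Mitsunobu etherification of 3 with prenol (3-methylbut-2-en-1-ol), PPh3 and DIAD in THF at 0 °C, a neutral redox condensation in which no free base is present; no new compound is formed (F0).

**Further compounds**
F1 | step 3 | (Z)-N-tert-butyl-C-(2-methylprop-1-en-1-yl)nitrone | CC(C)=C/C=[N+](\[O-])C(C)(C)C
F2 | step 3 | 2-tert-butyl-3-(2-methylprop-1-en-1-yl)-6-[(3-methylbut-2-en-1-yl)oxy]-2,3-dihydro-1,2-benzoxazol-4-yl trifluoromethanesulfonate (racemic) | CC(C)=CC1N(C(C)(C)C)Oc2cc(OCC=C(C)C)cc(OS(=O)(=O)C(F)(F)F)c21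
F3 | step 3 | 2-[1-(tert-butylamino)-3-methylbut-2-en-1-yl]-3-hydroxy-5-[(3-methylbut-2-en-1-yl)oxy]phenyl trifluoromethanesulfonate (racemic) | CC(C)=CC(NC(C)(C)C)c1c(O)cc(OCC=C(C)C)cc1OS(=O)(=O)C(F)(F)F
F4 | step 4 | 5-ethenyl-2,2-dimethyl-7-[(3-methylbut-2-en-1-yl)oxy]-2H-chromene | C=Cc1cc(OCC=C(C)C)cc2OC(C)(C)C=Cc12
F5 | step 4 | 9-{2-[2,2-dimethyl-7-[(3-methylbut-2-en-1-yl)oxy]-2H-chromen-5-yl]ethyl}-9-borabicyclo[3.3.1]nonane | CC(C)=CCOc1cc(CCB2C3CCCC2CCC3)c2C=CC(C)(C)Oc2c1
F0 | step 2 | none | none
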